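The data are simulated from invented constants; the scatter is artificial.

A one-step world gives Q one fate, so I tested that on the green run, working with the Q not yet in E. Its late gaps shrank at a steady rate λ = 0.152 h⁻¹, and summing them on gave a ceiling near 86.0%, so a second path, Q → D, was needed beside Q + J → L + E and Q + L → E + L; J + E → Z was also proposed.

| flask | Q | J | temperature | remark | time |
|---|---|---|---|---|---|
| green | 0.13 M | 0.25 mM | 48 °C | run made earlier |  |
| violet | 0.13 M | 0.57 mM | 64 °C | run made earlier |  |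
| blue | 0.20 M | 0.38 mM | 48 °C | run made earlier |  |
| delta | 0.13 M | 0.38 mM | 40 °C |  | 10 h |
| zeta | 0.13 M | 0.38 mM | 55 °C |  | 10 h |
| gamma | 0.13 M | 0.38 mM | 70 °C |  | 10 h |

| run | time / h | E / % |
|---|---|---|
| green | 0.667 | 3.6 |
| green | 2.00 | 16.7 |
| green | 4.00 | 36.2 |
| green | 6.00 | 49.2 |
| green | 8.00 | 58.8 |
| violet | 0.200 | 5.3 |
| violet | 0.417 | 15.3 |
| violet | 0.833 | 32.9 |
| violet | 1.33 | 49.0 |
| violet | 2.50 | 67.3 |
| blue | 1.50 | 20.8 |
| blue | 3.00 | 41.0 |
| blue | 5.00 | 58.7 |
| blue | 6.00 | 65.0 |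
| blue | 8.00 | 74.2 |

(each reading ± 0.5 percentage points)

- what was read earlier has a scatter of 0.5 percentage points, one standard deviation
- steps that have been proposed: Q + J -> L + E; Q + L -> E + L; Q -> D; J + E -> Z

- the best flask by amount of E, in percent of the Q charged; "all alike" if 1.5 percentage points covers them all (delta / zeta / gamma / all alike)
- amount of E at the end, in percent of the Q charged, delta
- amount of E at the end, in percent of the Q charged, zeta
- amount of E at the end, in percent of the Q charged, gamma

Green's ladder, as I read it, had a lag of 0.408 h while J made L, and then a growth time of 7.67 h beside a loss time of 47.2 h; these two act side by side on the same Q, so the growth time, shorter than the loss time, gave a share and not an order of events. The early fractional rate of the blue run was 1.47 times green's, with J charged 1.52 times green's and more Q, so I took growth as pseudo-first-order in Q with k proportional to J.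

The violet run, treated alike, gave a ceiling near 78.0% and λ = 0.874 h⁻¹. At 0.38 mM of J, k was 0.198 h⁻¹ at 48 °C and 0.454 h⁻¹ at 64 °C. I carried the split ρ, the rate of Q → D over the rate of Q → E (the inverse of a selectivity factor), taken at 0.38 mM of J and interpolated in ln ρ: 0.107 at 48 °C, 0.422 at 64 °C, and for zeta 0.195.

ceiling = growth / (growth + loss); λ = k + kρ; Q left = exp(−λ(t − lag)); E = ceiling × (what has left Q)

delta: ρ 0.0539, Q left 26.6%, E 69.6%

zeta: ρ 0.195, Q left 3.81%, E 80.5%

gamma: ρ 0.706, Q left 0.00390%, E 58.6%

My zeta stood highest. The forecast, reckoned separately, gave 68%, 80% and 58% for delta, zeta and gamma and named zeta, holding that “The runs fit simple living growth plus a first-order loss of Q.”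

    Q + J → L + E (k = 0.0160 M⁻¹ s⁻¹, Ea = 60.0 kJ mol⁻¹)
    Q + L → E + L, rate k2*[L]*[Q] (k = 0.450 M⁻¹ s⁻¹, Ea = 45.0 kJ mol⁻¹)
    Q → D (k = 9.30 × 10⁻⁵ s⁻¹, Ea = 112 kJ mol⁻¹)
    J + E → Z (k = 0.00310 M⁻¹ s⁻¹, Ea = 87.0 kJ mol⁻¹)
    (constants at 70 °C)

Delta gave 67.7% and gamma 61.8%, while zeta gave 79.9%, the most of the flasks, and at 10.0 h zeta held 16.8% as D with 3.3% of its Q left. Its ratio of D to E was 0.211, beside ρ = 0.195. Dividing ρ by the gain in J, a factor of 2.50, gave 0.0780 and a ceiling of 92.8% for a neighbour of zeta with 9.5 × 10⁻⁴ M of J, and at 10.0 h that neighbour held 91.2% of E and 8.72% of D.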